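## Retrosynthetic overview

- Cyclopentane numbering: C1 (CH3, CH2C(=O) arm), C2 (CH3, enoyl arm), C3–C5 (CH2). Last disconnections: hydroquinone from its dimethyl ether; enone arm by Nozaki–Hiyama–Kishi addition of an (E)-iodoalkene to a C2 aldehyde; skipped (Z)-alkene arm by opening a terminal epoxide on the C1 arm with a (Z)-alkenyllithium, whose geometry comes from trans-hydroalumination/iodination of but-2-yn-1-ol.
- Enabling feature: C1 and C2 are vicinal quaternary carbons with cis methyls, and their arms form a 1,5-dicarbonyl array O=C–C2–C1–CH2–C=O. Bonding the two carbonyl carbons to each other gives a temporary five-membered ring B, i.e. a cis-1,5-dimethylbicyclo[3.3.0]octane whose two C–CH3 bridgeheads are the carbonyl carbons of butane-2,3-dione.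
- Key step (Weiss–Cook condensation of butane-2,3-dione with two molecules of dimethyl 3-oxopentanedioate): ring B forms first by double aldol addition; ring A (the cyclopentane of the target) forms second, closed by the intramolecular Michael addition that makes the C1–C5 bond, with C5 activated by an ester and the C4 ketone.
- The activating groups are then removed (fourfold decarboxylation, Wolff–Kishner at C4) to give a meso ketone. Enantioselective deprotonation and ozonolysis of the enol ether cleave ring B into the two differentiated arm carbons (CH2–CO2H on C1, CHO on C2) and fix both quaternary stereocentres at once.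
- The arene is bought with its substitution pattern and joined as an arylmagnesium bromide to the (Z)-C4 unit.

Key step: step 1

Remark on the chemistry: in step 5 whichever antipode of the lithium amide delivers the drawn enantiomer is used; the two mirror-image amides are equally accessible.

## Route

Step 1
Reactants: 1 butane-2,3-dione; 2 dimethyl 3-oxopentanedioate (2 equiv)
Product: 5 tetramethyl cis-3,7-dihydroxy-1,5-dimethylbicyclo[3.3.0]octa-2,6-diene-2,4,6,8-tetracarboxylate (bis-enol form of the 3,7-dioxo tetraester), via hydroxy enone 3 (not isolated), via seco enone 4 (not isolated)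
Conditions: NaHCO3, H2O, 20 °C
Reagents that add atoms: none
Why: Weiss–Cook condensation, the established reaction of 1,2-diketones with 3-oxoglutarates: one molecule of 2 adds by two aldol reactions to both carbonyls of 1 and loses water to give hydroxy enone 3 (ring B); a second molecule of 2 adds in Michael fashion to the methyl-bearing β-carbon (C2–C3 bond), loss of the remaining hydroxyl regenerates an enone (4), and the pendant β-keto ester carbon then adds intramolecularly to the second methyl-bearing β-carbon, which forms the C1–C5 bond and closes ring A. Ring B therefore closes by aldol addition and ring A by a 5-exo-trig conjugate addition in which the nucleophilic carbon (future C5) carries an ester and a ketone that steps 2 and 4 remove. Both quaternary centres are set here; their cis relation is enforced by the ring fusion, because only the cis-bicyclo[3.3.0]octane is accessible (the Michael steps are reversible and the trans-fused isomer is highly strained). The selectivity required is clean 1:2 stoichiometry over oligomerisation; the mildly basic aqueous medium, from which the bis-enol 5 is expected to crystallise, should secure it. In one operation the step assembles all five ring carbons, both methyl-bearing quaternary carbons and both arm carbons from two simple acyclic reagents.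

Step 2
Reactants: 5 tetraester
Product: 6 cis-1,5-dimethylbicyclo[3.3.0]octane-3,7-dione (meso)
Conditions: 1 M HCl, AcOH, reflux
Reagents that add atoms: none
Why: Acid-catalysed ester hydrolysis and fourfold decarboxylation of the β-keto acid units should remove all four activating ester groups, and the quaternary bridgeheads cannot epimerise.

Step 3
Reactants: 6 cis-1,5-dimethylbicyclo[3.3.0]octane-3,7-dione
Product: 7 mono(2,2-dimethylpropane-1,3-diyl) ketal of 6
Conditions: 2,2-dimethylpropane-1,3-diol (1 equiv), TsOH·H2O (cat.), toluene, reflux, Dean–Stark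
Reagents that add atoms: 2,2-dimethylpropane-1,3-diol, OCC(C)(C)CO
Why: Acetal formation on one of the two equivalent ketones is statistical, and recovered 6 and bis-ketal can be recycled.

Step 4
Reactants: 7 monoketal
Product: 10 cis-1,5-dimethylbicyclo[3.3.0]octan-3-one (meso; 1R,5S), via hydrazone 8 (not isolated), via deoxygenated ketal 9 (not isolated)
Conditions: N2H4·H2O, KOH, diethylene glycol, 130 → 200 °C; then 2 M HCl, THF, 20 °C
Reagents that add atoms: water, O
Why: Wolff–Kishner reduction should remove the ring A carbonyl (the last activating group of the key step) while the base-stable ketal shields the ring B ketone, which aqueous acid then releases.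

Step 5
Reactants: 10 cis-1,5-dimethylbicyclo[3.3.0]octan-3-one
Product: 12 (1S,5R)-1,5-dimethyl-3-(trimethylsilyloxy)bicyclo[3.3.0]oct-2-ene, via lithium enolate 11 (not isolated)
Conditions: C2-symmetric bis(1-phenylethyl)amine of the handedness that gives 12, n-BuLi, LiCl, THF, −78 °C; then TMSCl and 10, −100 °C (in situ quench)
Reagents that add atoms: trimethylsilyl chloride, C[Si](C)(C)Cl
Why: Enantioselective deprotonation of a meso ketone by the C2-symmetric lithium bis(1-phenylethyl)amide with in situ silylation (a reaction type established for meso bicyclo[3.3.0]octan-3-ones and 4-substituted cyclohexanones) should remove a proton from only one of the two enantiotopic α-methylenes, here the CH2 on the (S)-bridgehead, which fixes the absolute configuration of both quaternary centres.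

Step 6
Reactants: 12 silyl enol ether
Product: 15 (4aR,7aR)-4a,7a-dimethylhexahydrocyclopenta[c]pyran-3(1H)-one, via aldehyde acid 13 (not isolated), via hydroxy acid 14 (not isolated)
Conditions: O3, CH2Cl2/MeOH, −78 °C; NaBH4, −78 → 20 °C; then 2 M HCl
Reagents that add atoms: ozone, [O-][O+]=O
Why: Ozonolysis of the silyl enol ether cleaves the temporary ring B between the former carbonyl carbon (which becomes CO2H on the CH2 arm of C1) and its α-carbon (which becomes CHO on C2), borohydride reduces the aldehyde, and the hydroxy acid should lactonise on acidification without touching a stereocentre.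

Step 7
Reactants: 15 lactone
Product: 16 (4aR,7aR)-4a,7a-dimethyloctahydrocyclopenta[c]pyran-3-ol (lactol; both anomers)
Conditions: iBu2AlH, CH2Cl2, −78 °C
Reagents that add atoms: none
Why: Partial reduction of a δ-lactone stops at the lactol because the tetrahedral aluminium hemiacetal is stable at −78 °C.

Step 8
Reactants: 16 lactol
Product: 17 [(1R,2R)-1,2-dimethyl-2-(prop-2-en-1-yl)cyclopentyl]methanol
Conditions: Ph3PCH3Br, KOtBu, THF, 0 → 50 °C
Reagents that add atoms: methyltriphenylphosphonium bromide, C[P+](c1ccccc1)(c1ccccc1)c1ccccc1.[Br-]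
Why: Wittig methylenation of the open hydroxy aldehyde form of the lactol gives the allyl group on C1 and frees the neopentyl alcohol on C2.

Step 9
Reactants: 17 alkenol
Product: 18 tert-butyl{[(1R,2R)-1,2-dimethyl-2-(prop-2-en-1-yl)cyclopentyl]methoxy}dimethylsilane
Conditions: TBSCl, imidazole, DMF, 20 °C
Reagents that add atoms: tert-butyldimethylsilyl chloride, CC(C)(C)[Si](C)(C)Cl
Why: Silyl ether formation prevents the neopentyl hydroxyl from opening the epoxide intramolecularly in steps 10 and 16.

Step 10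
Reactants: 18 silyl ether
Product: 19 tert-butyl{[(1R,2R)-1,2-dimethyl-2-(oxiran-2-ylmethyl)cyclopentyl]methoxy}dimethylsilane (both epimers at the oxirane carbon)
Conditions: mCPBA, CH2Cl2, 0 → 20 °C
Reagents that add atoms: 3-chloroperoxybenzoic acid, OOC(=O)c1cccc(Cl)c1
Why: Prilezhaev epoxidation of the only alkene; the new oxirane centre is inconsequential because it becomes a ketone in step 18.

Step 11
Reactants: 20 4-methoxy-2-methylphenol
Product: 21 2-bromo-4-methoxy-6-methylphenol
Conditions: NBS, CH2Cl2, 0 °C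
Reagents that add atoms: N-bromosuccinimide, O=C1CCC(=O)N1Br
Why: Electrophilic aromatic bromination is directed ortho to the free phenol, the para position and the other ortho position being blocked.

Step 12
Reactants: 21 2-bromo-4-methoxy-6-methylphenol
Product: 22 1-bromo-2,5-dimethoxy-3-methylbenzene
Conditions: MeI, K2CO3, acetone, reflux
Reagents that add atoms: iodomethane, CI
Why: Williamson O-methylation of the phenoxide gives the hydroquinone in a form that survives the organometallic steps.

Step 13
Reactants: 23 but-2-yn-1-ol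
Product: 25 (2Z)-3-iodobut-2-en-1-ol, via alkenylaluminate 24 (not isolated)
Conditions: NaAlH2(OCH2CH2OMe)2, THF, 0 → 20 °C; then I2, THF, −78 °C
Reagents that add atoms: iodine, II
Why: Hydroxyl-directed trans-hydroalumination of the propargylic alcohol places aluminium on C3 in a five-membered alkoxyaluminate, and iodinolysis with retention gives the (Z)-iodoalkene that carries the Z geometry of the target's trisubstituted alkene.

Step 14
Reactants: 25 (2Z)-3-iodobut-2-en-1-ol
Product: 26 (2Z)-1-bromo-3-iodobut-2-ene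
Conditions: CBr4, PPh3, CH2Cl2, 0 °C
Reagents that add atoms: tetrabromomethane, BrC(Br)(Br)Br
Why: Appel bromination converts the primary allylic alcohol under neutral conditions without allylic transposition or loss of geometry.

Step 15
Reactants: 22 1-bromo-2,5-dimethoxy-3-methylbenzene; 26 (2Z)-1-bromo-3-iodobut-2-ene
Product: 28 1-[(2Z)-3-iodobut-2-en-1-yl]-2,5-dimethoxy-3-methylbenzene, via arylmagnesium bromide 27 (not isolated)
Conditions: 22, Mg, THF, reflux; then CuI (5 mol %), 26, −30 → 0 °C
Reagents that add atoms: none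
Why: Copper-catalysed SN2 allylation of an aryl Grignard reagent should occur at the primary carbon, because SN2' attack would have to take place at the fully substituted iodine-bearing carbon, and the alkenyl iodide is far less reactive than the allylic bromide.

Step 16
Reactants: 28 aryl-substituted (Z)-iodoalkene (1.5 equiv); 19 epoxide
Product: 30 (4Z)-1-[(1R,2R)-2-{[tert-butyl(dimethyl)silyl]oxymethyl}-1,2-dimethylcyclopentyl]-6-(2,5-dimethoxy-3-methylphenyl)-4-methylhex-4-en-2-ol (both C2 epimers), via alkenyllithium 29 (not isolated)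
Conditions: 28, t-BuLi (2 equiv per 28), Et2O, −78 °C; then 19, BF3·OEt2, −78 °C
Reagents that add atoms: none
Why: Iodine–lithium exchange proceeds with retention of alkene geometry, and BF3-promoted opening of the terminal epoxide at its CH2 terminus by the alkenyllithium should give the homoallylic alcohol with the skipped (Z)-alkene in place.

Step 17
Reactants: 30 silyl ether
Product: 31 (4Z)-6-(2,5-dimethoxy-3-methylphenyl)-1-[(1R,2R)-2-(hydroxymethyl)-1,2-dimethylcyclopentyl]-4-methylhex-4-en-2-ol
Conditions: Bu4NF, THF, 20 °C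
Reagents that add atoms: none
Why: Fluoride-mediated cleavage of the silyl ether is done at the diol stage, before the base-sensitive β,γ-unsaturated ketone exists.

Step 18
Reactants: 31 diol
Product: 32 (1R,2R)-2-[(4Z)-6-(2,5-dimethoxy-3-methylphenyl)-4-methyl-2-oxohex-4-en-1-yl]-1,2-dimethylcyclopentane-1-carbaldehyde
Conditions: Dess–Martin periodinane, pyridine, CH2Cl2, 0 → 20 °C
Reagents that add atoms: none
Why: Dess–Martin oxidation of both the secondary and the neopentyl primary alcohol under buffered, non-basic conditions should leave the β,γ-unsaturated ketone unconjugated, and the aldehyde has no α-hydrogen to lose.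

Step 19
Reactants: 33 2-methylbut-3-yn-2-ol
Product: 35 (3E)-4-iodo-2-methylbut-3-en-2-ol, via alkenylstannane 34 (not isolated)
Conditions: Bu3SnH, PdCl2(PPh3)2 (2 mol %), THF, 20 °C; then I2, CH2Cl2, 0 °C
Reagents that add atoms: iodine, II
Why: Palladium-catalysed syn-hydrostannation of the terminal alkyne puts tin on the terminal carbon, distal to the bulky tertiary carbinol, and iododestannylation with retention gives the (E)-iodoalkene.

Step 20
Reactants: 32 keto aldehyde; 35 (3E)-4-iodo-2-methylbut-3-en-2-ol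
Product: 36 (4Z)-1-[(1R,2R)-2-[(2E)-1,4-dihydroxy-4-methylpent-2-en-1-yl]-1,2-dimethylcyclopentyl]-6-(2,5-dimethoxy-3-methylphenyl)-4-methylhex-4-en-2-one (both carbinol epimers)
Conditions: CrCl2, NiCl2 (1 mol %), DMSO, 20 °C
Reagents that add atoms: none
Why: In the Nozaki–Hiyama–Kishi reaction the alkenylchromium species adds to the aldehyde chemoselectively in the presence of the ketone, tolerates the free tertiary alcohol and retains the E geometry, and the new carbinol configuration is irrelevant.

Step 21
Reactants: 36 allylic alcohol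
Product: 37 (4Z)-6-(2,5-dimethoxy-3-methylphenyl)-1-[(1R,2R)-2-[(2E)-4-hydroxy-4-methylpent-2-enoyl]-1,2-dimethylcyclopentyl]-4-methylhex-4-en-2-one
Conditions: Dess–Martin periodinane, pyridine, CH2Cl2, 0 °C
Reagents that add atoms: none
Why: Dess–Martin oxidation converts the secondary allylic alcohol into the enone, while the tertiary alcohol cannot be oxidised.

Step 22
Reactants: 37 hydroquinone dimethyl ether
Product: 39 target, 2-{(2Z)-6-[(1R,2R)-2-[(2E)-4-hydroxy-4-methylpent-2-enoyl]-1,2-dimethylcyclopentyl]-3-methyl-5-oxohex-2-en-1-yl}-6-methylbenzene-1,4-diol, via quinone 38 (not isolated)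
Conditions: (NH4)2Ce(NO3)6, MeCN/H2O, 0 °C; EtOAc extraction; then aq. Na2S2O4, 20 °C
Reagents that add atoms: water, O
Why: Oxidative demethylation of the 1,4-dimethoxyarene by tetravalent cerium gives the para-quinone without acid or base strong enough to isomerise or cyclise the side chains, and dithionite should then reduce only the quinone.

## Compound list

1 | butane-2,3-dione | CC(=O)C(C)=O | starting material
2 | dimethyl 3-oxopentanedioate | COC(=O)CC(=O)CC(=O)OC | starting material
3 | dimethyl 5-hydroxy-4,5-dimethyl-2-oxocyclopent-3-ene-1,3-dicarboxylate (racemic hydroxy enone, ring B) | COC(=O)C1C(=O)C(C(=O)OC)=C(C)C1(C)O | intermediate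
4 | dimethyl 5-(1,5-dimethoxy-1,3,5-trioxopentan-2-yl)-4,5-dimethyl-2-oxocyclopent-3-ene-1,3-dicarboxylate (racemic seco enone) | COC(=O)CC(=O)C(C(=O)OC)C1(C)C(C(=O)OC)C(=O)C(C(=O)OC)=C1C | intermediate
5 | tetramethyl cis-3,7-dihydroxy-1,5-dimethylbicyclo[3.3.0]octa-2,6-diene-2,4,6,8-tetracarboxylate (bis-enol; C4 and C8 configuration not defined) | OC2=C(C(=O)OC)[C@@]1(C)C(C(=O)OC)C(O)=C(C(=O)OC)[C@@]1(C)C2C(=O)OC | intermediate
6 | cis-1,5-dimethylbicyclo[3.3.0]octane-3,7-dione (meso) | O=C2C[C@@]1(C)CC(=O)C[C@@]1(C)C2 | intermediate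
7 | cis-1,5-dimethylbicyclo[3.3.0]octane-3,7-dione mono(2,2-dimethylpropane-1,3-diyl) ketal | O1CC(C)(C)COC12C[C@@]3(C)CC(=O)C[C@@]3(C)C2 | intermediate
8 | hydrazone of 7 | O1CC(C)(C)COC12C[C@@]3(C)CC(=NN)C[C@@]3(C)C2 | intermediate
9 | cis-1,5-dimethylbicyclo[3.3.0]octan-3-one 2,2-dimethylpropane-1,3-diyl ketal | O1CC(C)(C)COC12C[C@@]3(C)CCC[C@@]3(C)C2 | intermediate
10 | (1R,5S)-1,5-dimethylbicyclo[3.3.0]octan-3-one (cis, meso) | O=C2C[C@@]1(C)CCC[C@@]1(C)C2 | intermediate
11 | lithium (1S,5R)-1,5-dimethylbicyclo[3.3.0]oct-2-en-3-olate | [Li]OC1=C[C@]2(C)CCC[C@]2(C)C1 | intermediate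
12 | (1S,5R)-1,5-dimethyl-3-(trimethylsilyloxy)bicyclo[3.3.0]oct-2-ene | C[Si](C)(C)OC1=C[C@]2(C)CCC[C@]2(C)C1 | intermediate
13 | 2-[(1R,2R)-2-formyl-1,2-dimethylcyclopentyl]acetic acid | OC(=O)C[C@@]1(C)CCC[C@@]1(C)C=O | intermediate
14 | 2-[(1R,2R)-2-(hydroxymethyl)-1,2-dimethylcyclopentyl]acetic acid | OC(=O)C[C@@]1(C)CCC[C@@]1(C)CO | intermediate
15 | (4aR,7aR)-4a,7a-dimethylhexahydrocyclopenta[c]pyran-3(1H)-one | O=C2C[C@@]1(C)CCC[C@@]1(C)CO2 | intermediate
16 | (4aR,7aR)-4a,7a-dimethyloctahydrocyclopenta[c]pyran-3-ol (both anomers) | OC2C[C@@]1(C)CCC[C@@]1(C)CO2 | intermediate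
17 | [(1R,2R)-1,2-dimethyl-2-(prop-2-en-1-yl)cyclopentyl]methanol | C=CC[C@@]1(C)CCC[C@@]1(C)CO | intermediate
18 | tert-butyl{[(1R,2R)-1,2-dimethyl-2-(prop-2-en-1-yl)cyclopentyl]methoxy}dimethylsilane | C=CC[C@@]1(C)CCC[C@@]1(C)CO[Si](C)(C)C(C)(C)C | intermediate
19 | tert-butyl{[(1R,2R)-1,2-dimethyl-2-(oxiran-2-ylmethyl)cyclopentyl]methoxy}dimethylsilane (both oxirane epimers) | C1OC1C[C@@]2(C)CCC[C@@]2(C)CO[Si](C)(C)C(C)(C)C | intermediate
20 | 4-methoxy-2-methylphenol | COc1ccc(O)c(C)c1 | starting material
21 | 2-bromo-4-methoxy-6-methylphenol | COc1cc(C)c(O)c(Br)c1 | intermediate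
22 | 1-bromo-2,5-dimethoxy-3-methylbenzene | COc1cc(C)c(OC)c(Br)c1 | intermediate
23 | but-2-yn-1-ol | CC#CCO | starting material
24 | sodium 2,2-bis(2-methoxyethoxy)-3-methyl-2,5-dihydro-1,2-oxaluminol-2-uide (cyclic alkenylaluminate) | CC1=CCO[Al-]1(OCCOC)OCCOC.[Na+] | intermediate
25 | (2Z)-3-iodobut-2-en-1-ol | C/C(I)=C/CO | intermediate
26 | (2Z)-1-bromo-3-iodobut-2-ene | C/C(I)=C/CBr | intermediate
27 | (2,5-dimethoxy-3-methylphenyl)magnesium bromide | COc1cc(C)c(OC)c([Mg]Br)c1 | intermediate
28 | 1-[(2Z)-3-iodobut-2-en-1-yl]-2,5-dimethoxy-3-methylbenzene | C/C(I)=C/Cc1cc(OC)cc(C)c1OC | intermediate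
29 | [4-(2,5-dimethoxy-3-methylphenyl)but-2-en-2-yl]lithium (Li cis to the ArCH2 group) | C/C([Li])=C/Cc1cc(OC)cc(C)c1OC | intermediate
30 | (4Z)-1-[(1R,2R)-2-{[tert-butyl(dimethyl)silyl]oxymethyl}-1,2-dimethylcyclopentyl]-6-(2,5-dimethoxy-3-methylphenyl)-4-methylhex-4-en-2-ol (both C2 epimers) | C/C(=C/Cc1cc(OC)cc(C)c1OC)CC(O)C[C@@]1(C)CCC[C@@]1(C)CO[Si](C)(C)C(C)(C)C | intermediate
31 | (4Z)-6-(2,5-dimethoxy-3-methylphenyl)-1-[(1R,2R)-2-(hydroxymethyl)-1,2-dimethylcyclopentyl]-4-methylhex-4-en-2-ol (both C2 epimers) | C/C(=C/Cc1cc(OC)cc(C)c1OC)CC(O)C[C@@]1(C)CCC[C@@]1(C)CO | intermediate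
32 | (1R,2R)-2-[(4Z)-6-(2,5-dimethoxy-3-methylphenyl)-4-methyl-2-oxohex-4-en-1-yl]-1,2-dimethylcyclopentane-1-carbaldehyde | C/C(=C/Cc1cc(OC)cc(C)c1OC)CC(=O)C[C@@]1(C)CCC[C@@]1(C)C=O | intermediate
33 | 2-methylbut-3-yn-2-ol | CC(C)(O)C#C | starting material
34 | (3E)-2-methyl-4-(tributylstannyl)but-3-en-2-ol | CCCC[Sn](CCCC)(CCCC)/C=C/C(C)(C)O | intermediate
35 | (3E)-4-iodo-2-methylbut-3-en-2-ol | CC(C)(O)/C=C/I | intermediate
36 | (4Z)-1-[(1R,2R)-2-[(2E)-1,4-dihydroxy-4-methylpent-2-en-1-yl]-1,2-dimethylcyclopentyl]-6-(2,5-dimethoxy-3-methylphenyl)-4-methylhex-4-en-2-one (both carbinol epimers) | C/C(=C/Cc1cc(OC)cc(C)c1OC)CC(=O)C[C@@]1(C)CCC[C@@]1(C)C(O)/C=C/C(C)(C)O | intermediate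
37 | (4Z)-6-(2,5-dimethoxy-3-methylphenyl)-1-[(1R,2R)-2-[(2E)-4-hydroxy-4-methylpent-2-enoyl]-1,2-dimethylcyclopentyl]-4-methylhex-4-en-2-one | C/C(=C/Cc1cc(OC)cc(C)c1OC)CC(=O)C[C@@]1(C)CCC[C@@]1(C)C(=O)/C=C/C(C)(C)O | intermediate
38 | 2-{(2Z)-6-[(1R,2R)-2-[(2E)-4-hydroxy-4-methylpent-2-enoyl]-1,2-dimethylcyclopentyl]-3-methyl-5-oxohex-2-en-1-yl}-6-methylcyclohexa-2,5-diene-1,4-dione | C/C(=C/CC1=CC(=O)C=C(C)C1=O)CC(=O)C[C@@]1(C)CCC[C@@]1(C)C(=O)/C=C/C(C)(C)O | intermediate
39 | 2-{(2Z)-6-[(1R,2R)-2-[(2E)-4-hydroxy-4-methylpent-2-enoyl]-1,2-dimethylcyclopentyl]-3-methyl-5-oxohex-2-en-1-yl}-6-methylbenzene-1,4-diol | C/C(=C/Cc1cc(O)cc(C)c1O)CC(=O)C[C@@]1(C)CCC[C@@]1(C)C(=O)/C=C/C(C)(C)O | target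

## Step count and risks

Total step count: 22. Longest linear sequence: 16 steps (steps 1–10, 16–18, 20–22).

Steps most likely to fail:

1. Step 5. The bulky amide may discriminate poorly between the two enantiotopic, neopentyl-type α-methylenes, or deprotonation may be slow enough for proton exchange between enolate and ketone, either of which erodes the enantiomeric purity of everything downstream. The fallback replaces asymmetric deprotonation by a resolution; it sets out from 10 and comes back at 15. Baeyer–Villiger oxidation of meso ketone 10 (CF3CO3H, Na2HPO4, CH2Cl2) inserts oxygen next to either α-methylene and should give racemic cis-4a,7a-dimethylhexahydrocyclopenta[c]pyran-3(1H)-one F1. Aminolysis with (1S)-1-phenylethanamine and AlMe3 gives two diastereomeric hydroxy amides, which are separated by chromatography or crystallisation into 2-[(1R,2R)-2-(hydroxymethyl)-1,2-dimethylcyclopentyl]-N-[(1S)-1-phenylethyl]acetamide F2 and its (1S,2S)-cyclopentyl diastereomer F3. Heating F2 with 1 M H2SO4 in dioxane relactonises it to 15 and releases the amine.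

2. Step 20. Addition of the alkenylchromium reagent to an aldehyde flanked by two quaternary carbons may be slow, which leaves time for Lewis-acid-mediated intramolecular aldol closure of the keto aldehyde or reduction of the aldehyde. The fallback adds a more reactive alkenyllithium before the ketone exists; it sets out from 30 and comes back at 37. The secondary alcohol of 30 is silylated (TIPSOTf, 2,6-lutidine) to the bis-silyl ether F8. The primary silyl ether is cleaved selectively (pyridinium tosylate, MeOH) to the primary alcohol F9. Dess–Martin oxidation gives the aldehyde F10. Iodoalkene 35 is converted by t-BuLi (3 equiv, Et2O, −78 °C) into the dilithio alkoxide alkenyllithium F11, which adds to F10 to give the diol F12. Bu4NF removes the TIPS group to give the triol F13. Dess–Martin oxidation of both secondary carbinols then gives 37.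

3. Step 16. Proton transfer from the doubly activated ArCH2–CH= methylene may quench the alkenyllithium, or the Lewis acid may rearrange the epoxide or trigger participation of the silyl ether oxygen before the C–C bond forms. The fallback builds the ketone by Claisen acylation instead of epoxide opening; it sets out from 28 and lactone 15 (bypassing steps 7–10) and comes back at 32. Coupling of 28 with BrZnCH2CO2tBu catalysed by Pd(PPh3)4 should give tert-butyl (3Z)-5-(2,5-dimethoxy-3-methylphenyl)-3-methylpent-3-enoate F4 with retention of geometry. Deprotonation with LiN(iPr)2 (THF, −78 °C) gives the lithium dienolate F5, which is acylated at its α-carbon by lactone 15 to the hydroxy β-keto ester F6. Treatment with CF3CO2H in CH2Cl2 and gentle warming cleaves the tert-butyl ester and decarboxylates to the hydroxy ketone F7. Dess–Martin oxidation of the primary alcohol gives 32.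

Further compounds
F1 | step 5 | rac-cis-4a,7a-dimethylhexahydrocyclopenta[c]pyran-3(1H)-one (both enantiomers) | O=C2C[C@@]1(C)CCC[C@@]1(C)CO2.O=C2C[C@]1(C)CCC[C@]1(C)CO2
F2 | step 5 | 2-[(1R,2R)-2-(hydroxymethyl)-1,2-dimethylcyclopentyl]-N-[(1S)-1-phenylethyl]acetamide | C[C@H](NC(=O)C[C@@]1(C)CCC[C@@]1(C)CO)c1ccccc1
F3 | step 5 | 2-[(1S,2S)-2-(hydroxymethyl)-1,2-dimethylcyclopentyl]-N-[(1S)-1-phenylethyl]acetamide | C[C@H](NC(=O)C[C@]1(C)CCC[C@]1(C)CO)c1ccccc1
F4 | step 16 | tert-butyl (3Z)-5-(2,5-dimethoxy-3-methylphenyl)-3-methylpent-3-enoate | C/C(=C/Cc1cc(OC)cc(C)c1OC)CC(=O)OC(C)(C)C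
F5 | step 16 | lithium dienolate of F4 (enolate geometry not defined) | C/C(=C/Cc1cc(OC)cc(C)c1OC)C=C(O[Li])OC(C)(C)C
F6 | step 16 | tert-butyl (3Z)-5-(2,5-dimethoxy-3-methylphenyl)-2-{2-[(1R,2R)-2-(hydroxymethyl)-1,2-dimethylcyclopentyl]acetyl}-3-methylpent-3-enoate (both C2 epimers) | C/C(=C/Cc1cc(OC)cc(C)c1OC)C(C(=O)OC(C)(C)C)C(=O)C[C@@]1(C)CCC[C@@]1(C)CO
F7 | step 16 | (4Z)-6-(2,5-dimethoxy-3-methylphenyl)-1-[(1R,2R)-2-(hydroxymethyl)-1,2-dimethylcyclopentyl]-4-methylhex-4-en-2-one | C/C(=C/Cc1cc(OC)cc(C)c1OC)CC(=O)C[C@@]1(C)CCC[C@@]1(C)CO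
F8 | step 20 | bis-silyl ether of 31 (secondary O-triisopropylsilyl, primary O-tert-butyldimethylsilyl) | C/C(=C/Cc1cc(OC)cc(C)c1OC)CC(O[Si](C(C)C)(C(C)C)C(C)C)C[C@@]1(C)CCC[C@@]1(C)CO[Si](C)(C)C(C)(C)C
F9 | step 20 | [(1R,2R)-2-{(4Z)-6-(2,5-dimethoxy-3-methylphenyl)-4-methyl-2-[tri(propan-2-yl)silyloxy]hex-4-en-1-yl}-1,2-dimethylcyclopentyl]methanol | C/C(=C/Cc1cc(OC)cc(C)c1OC)CC(O[Si](C(C)C)(C(C)C)C(C)C)C[C@@]1(C)CCC[C@@]1(C)CO
F10 | step 20 | (1R,2R)-2-{(4Z)-6-(2,5-dimethoxy-3-methylphenyl)-4-methyl-2-[tri(propan-2-yl)silyloxy]hex-4-en-1-yl}-1,2-dimethylcyclopentane-1-carbaldehyde | C/C(=C/Cc1cc(OC)cc(C)c1OC)CC(O[Si](C(C)C)(C(C)C)C(C)C)C[C@@]1(C)CCC[C@@]1(C)C=O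
F11 | step 20 | lithium (3E)-4-lithio-2-methylbut-3-en-2-olate | [Li]/C=C/C(C)(C)O[Li]
F12 | step 20 | (2E)-1-[(1R,2R)-2-{(4Z)-6-(2,5-dimethoxy-3-methylphenyl)-4-methyl-2-[tri(propan-2-yl)silyloxy]hex-4-en-1-yl}-1,2-dimethylcyclopentyl]-4-methylpent-2-ene-1,4-diol | C/C(=C/Cc1cc(OC)cc(C)c1OC)CC(O[Si](C(C)C)(C(C)C)C(C)C)C[C@@]1(C)CCC[C@@]1(C)C(O)/C=C/C(C)(C)O
F13 | step 20 | (2E)-1-[(1R,2R)-2-[(4Z)-6-(2,5-dimethoxy-3-methylphenyl)-2-hydroxy-4-methylhex-4-en-1-yl]-1,2-dimethylcyclopentyl]-4-methylpent-2-ene-1,4-diol | C/C(=C/Cc1cc(OC)cc(C)c1OC)CC(O)C[C@@]1(C)CCC[C@@]1(C)C(O)/C=C/C(C)(C)O
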